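**Retrosynthetic overview**

1. Numbering: C1–C5 pentyl, oxolane O–C6–C7–C8–C9, carbinol C10, C11–C19 non-8-enyl. The acyloxy carbon C7 and the ring carbon C9 are mirror images of each other across the C8 methylene, so C5–C11 is a masked meso-hepta-1,6-diene-3,5-diol.
2. Late disconnections: C10–C11 (non-8-enyl Grignard on the C10 aldehyde under chelate control), the C7 ester (tetradecanoyl chloride), C4–C5 (butyl cuprate on a C5 tosylate).
3. Oxolane: the O9–C6 bond comes from 5-exo opening of a C5/C6 oxirane by O9 with inversion at C6 (gives 2,3-cis and 2,5-trans).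
4. Oxirane: L-(+)-tartrate/titanium epoxidation of one of the two enantiotopic vinyl carbinol arms of the meso diol, which is made from methyl vinyl ketone and acrolein by aldol addition and syn reduction.
5. Ring order: oxirane first (step 3, transient), then the oxolane (step 4, the only ring of the target).

Key step: step 3

Remark: the arm taken as matched with L-(+)-tartrate is the one whose carbinol is S (ranking OH > vinyl > CH2), as in the kinetic resolution of secondary allylic alcohols; the aldol 4 is racemic, which does not matter because either enantiomer gives the same meso diol 6.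

**Route**

Step 1
Reactants: 1 but-3-en-2-one (methyl vinyl ketone); 2 prop-2-enal (acrolein)
Product: 4 rac-5-hydroxyhepta-1,6-dien-3-one, via lithium buta-1,3-dien-2-olate 3 (not isolated)
Conditions: LDA (1.05 equiv), THF, −78 °C, slow addition of 1; then 2, −78 °C; sat. aq. NH4Cl at −78 °C
Reagents that add atoms: none
Why: Directed aldol addition: kinetic deprotonation of the methyl group of 1 gives the cross-conjugated lithium enolate 3, which should add 1,2 to the aldehyde of acrolein at −78 °C, slow addition of 1 to excess base keeping Michael oligomerisation down.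

Step 2
Reactants: 4 rac-5-hydroxyhepta-1,6-dien-3-one
Product: 6 meso-(3R,5S)-hepta-1,6-diene-3,5-diol, via diethylboron chelate 5 (not isolated)
Conditions: Et2BOMe (1.1 equiv), THF/MeOH 4:1, −78 °C; NaBH4 (1.1 equiv), −78 °C; then MeOH, repeated co-evaporation
Reagents that add atoms: none
Why: Narasaka–Prasad reduction: the boron chelate 5 holds the β-alkoxy ketone in a half-chair and hydride is delivered axially and 1,2 to the activated carbonyl, so the new hydroxyl is set syn to the old one, and a syn-1,3-diol with two vinyl ends is the achiral meso compound.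

Step 3
Reactants: 6 meso-(3R,5S)-hepta-1,6-diene-3,5-diol
Product: 7 (1S,3R)-1-[(2R)-oxiran-2-yl]pent-4-ene-1,3-diol (erythro mono-epoxide)
Conditions: Ti(OiPr)4 (0.3 equiv), L-(+)-diisopropyl tartrate (0.36 equiv), anhydrous t-BuOOH (1.3 equiv), 4 Å MS, CH2Cl2, −20 °C; Me2S quench, triethanolamine, filtration through silica (non-aqueous work-up)
Reagents that add atoms: tert-butyl hydroperoxide, CC(C)(C)OO
Why: This is a Sharpless asymmetric epoxidation used to select between enantiotopic groups, the reaction type known for divinylcarbinol and meso bis(secondary allylic) diols: one carbinol exchanges onto the dimeric titanium tartrate and the titanium-bound tert-butyl peroxide passes its distal oxygen to the vinyl group of that same alkoxide. The oxirane closes in this single concerted oxygen-atom transfer, which forms the C5–O and C6–O bonds together (a [2+1] addition to the alkene, not a chain cyclisation). With L-(+)-tartrate the arm with the S carbinol is the matched one, because on the face the tartrate serves its hydrogen and not its carbon chain points into the catalyst; the R arm is mismatched and should remain. The new stereocentre C6 is set by that same face choice, oxygen arriving erythro (anti in the zigzag) to the C7 hydroxyl, and the choice of arm turns the mirror-related C7 and C9 into defined S and R centres. The step needs selectivity between the two arms and between the two faces of the chosen vinyl group, and both are secured by the secondary carbinol next to each alkene acting against the tartrate. Any enantiomeric mono-epoxide still carries a free matched arm and should be consumed to bis-epoxide, which is expected to raise the enantiomeric purity of 7 as conversion proceeds.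

Step 4
Reactants: 7 (1S,3R)-1-[(2R)-oxiran-2-yl]pent-4-ene-1,3-diol
Product: 8 (2S,3S,5R)-5-ethenyl-2-(hydroxymethyl)oxolan-3-ol
Conditions: CSA (0.1 equiv), CH2Cl2, 0 °C to rt
Reagents that add atoms: none
Why: Acid-catalysed intramolecular opening of a 4,5-epoxy alcohol: O9 should attack the protonated oxirane at C6 from the rear in the 5-exo-tet mode (preferred over 6-endo attack at C5), inverting C6 so that the erythro C6/C7 pair becomes 2,3-cis and the syn-1,3-diol becomes the 2,5-trans oxolane; base is avoided to exclude Payne rearrangement.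

Step 5
Reactants: 8 (2S,3S,5R)-5-ethenyl-2-(hydroxymethyl)oxolan-3-ol
Product: 9 [(2S,3S,5R)-5-ethenyl-3-hydroxyoxolan-2-yl]methyl 4-methylbenzenesulfonate
Conditions: TsCl (1.1 equiv), pyridine, CH2Cl2, −10 to 0 °C
Reagents that add atoms: 4-methylbenzenesulfonyl chloride, Cc1ccc(cc1)S(=O)(=O)Cl
Why: Selective sulfonylation: the unhindered primary hydroxyl should react with TsCl much faster than the secondary ring hydroxyl at low temperature, and no stereocentre is touched.

Step 6
Reactants: 9 [(2S,3S,5R)-5-ethenyl-3-hydroxyoxolan-2-yl]methyl 4-methylbenzenesulfonate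
Product: 10 (2S,3S,5R)-5-ethenyl-2-pentyloxolan-3-ol
Conditions: n-Bu2CuLi (4 equiv, from n-BuLi and CuI), Et2O, −40 to −10 °C; aq. NH4Cl/NH3
Reagents that add atoms: lithium dibutylcuprate (from n-butyllithium and copper(I) iodide), [Li+].CCCC[Cu-]CCCC
Why: SN2 displacement of a primary tosylate by a Gilman cuprate forms C4–C5; the excess reagent covers deprotonation of the free C7 hydroxyl, and the vinyl group and the allylic ring ether are not expected to react.

Step 7
Reactants: 10 (2S,3S,5R)-5-ethenyl-2-pentyloxolan-3-ol; 11 tetradecanoyl chloride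
Product: 12 (2S,3S,5R)-5-ethenyl-2-pentyloxolan-3-yl tetradecanoate
Conditions: 11 (1.2 equiv), pyridine, DMAP (0.1 equiv), CH2Cl2, 0 °C to rt
Reagents that add atoms: none
Why: DMAP-catalysed acylation of the only free hydroxyl (C7) by the acid chloride; the C7–O bond is not broken, so configuration is retained.

Step 8
Reactants: 12 (2S,3S,5R)-5-ethenyl-2-pentyloxolan-3-yl tetradecanoate
Product: 14 (2S,3S,5R)-5-formyl-2-pentyloxolan-3-yl tetradecanoate, via secondary ozonide 13 (not isolated)
Conditions: O3, CH2Cl2, −78 °C; PPh3, −78 °C to rt; used crude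
Reagents that add atoms: ozone, [O-][O+]=O
Why: Ozonolysis (Criegee mechanism) of the only alkene through ozonide 13 and reduction by PPh3 should give the C10 aldehyde; ester and ring ether are inert, and the α-alkoxy aldehyde is carried on crude to avoid epimerisation at C9.

Step 9
Reactants: 15 9-bromonon-1-ene
Product: 16 non-8-en-1-ylmagnesium bromide (Et2O solution)
Conditions: Mg turnings, I2 (cat.), Et2O, gentle reflux
Reagents that add atoms: magnesium, [Mg]
Why: Grignard reagent formation by insertion of magnesium into the primary C–Br bond; the remote terminal alkene does not interfere.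

Step 10
Reactants: 14 (2S,3S,5R)-5-formyl-2-pentyloxolan-3-yl tetradecanoate; 16 non-8-en-1-ylmagnesium bromide
Product: 17 (2S,3S,5R)-5-[(1R)-1-hydroxydec-9-en-1-yl]-2-pentyloxolan-3-yl tetradecanoate (target)
Conditions: MgBr2·OEt2 (1.5 equiv), CH2Cl2, −78 °C; then 16 (1.3 equiv, Et2O), −78 °C; sat. aq. NH4Cl at −78 °C
Reagents that add atoms: none
Why: Chelation-controlled (Cram chelate) Grignard addition: magnesium bridges the aldehyde oxygen and the ring oxygen and the nucleophile should attack the locked carbonyl on the side of the C9 hydrogen, giving the threo (9R,10R) carbinol, while at −78 °C the aldehyde reacts much faster than the secondary ester and the trans-disposed C7 ester cannot take up the C10 alkoxide.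

**Compound list**

1 | but-3-en-2-one (methyl vinyl ketone) | CC(=O)C=C | starting material
2 | prop-2-enal (acrolein) | C=CC=O | starting material
3 | lithium buta-1,3-dien-2-olate (kinetic enolate of 1) | [Li]OC(=C)C=C | intermediate
4 | rac-5-hydroxyhepta-1,6-dien-3-one | C=CC(=O)CC(O)C=C | intermediate
5 | 5-[(diethylboranyl)oxy]hepta-1,6-dien-3-one (boron chelate of 4, B coordinated by the ketone oxygen) | C=CC(=O)CC(C=C)OB(CC)CC | intermediate
6 | meso-(3R,5S)-hepta-1,6-diene-3,5-diol | C=C[C@H](O)C[C@H](O)C=C | intermediate
7 | (1S,3R)-1-[(2R)-oxiran-2-yl]pent-4-ene-1,3-diol | C=C[C@H](O)C[C@H](O)[C@H]1CO1 | intermediate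
8 | (2S,3S,5R)-5-ethenyl-2-(hydroxymethyl)oxolan-3-ol (CH2OH and OH cis, vinyl trans to CH2OH) | C=C[C@H]1C[C@H](O)[C@H](CO)O1 | intermediate
9 | [(2S,3S,5R)-5-ethenyl-3-hydroxyoxolan-2-yl]methyl 4-methylbenzenesulfonate | C=C[C@H]1C[C@H](O)[C@H](COS(=O)(=O)c2ccc(C)cc2)O1 | intermediate
10 | (2S,3S,5R)-5-ethenyl-2-pentyloxolan-3-ol | C=C[C@H]1C[C@H](O)[C@H](CCCCC)O1 | intermediate
11 | tetradecanoyl (myristoyl) chloride | CCCCCCCCCCCCCC(=O)Cl | starting material
12 | (2S,3S,5R)-5-ethenyl-2-pentyloxolan-3-yl tetradecanoate | C=C[C@H]1C[C@H](OC(=O)CCCCCCCCCCCCC)[C@H](CCCCC)O1 | intermediate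
13 | (2S,3S,5R)-2-pentyl-5-(1,2,4-trioxolan-3-yl)oxolan-3-yl tetradecanoate (secondary ozonide, trioxolane carbon unassigned) | O1COOC1[C@H]2C[C@H](OC(=O)CCCCCCCCCCCCC)[C@H](CCCCC)O2 | intermediate
14 | (2S,3S,5R)-5-formyl-2-pentyloxolan-3-yl tetradecanoate | O=C[C@H]1C[C@H](OC(=O)CCCCCCCCCCCCC)[C@H](CCCCC)O1 | intermediate
15 | 9-bromonon-1-ene | C=CCCCCCCCBr | starting material
16 | non-8-en-1-ylmagnesium bromide | C=CCCCCCCC[Mg]Br | intermediate
17 | (2S,3S,5R)-5-[(1R)-1-hydroxydec-9-en-1-yl]-2-pentyloxolan-3-yl tetradecanoate, chain descriptors (6S,7S,9R,10R) | C=CCCCCCCC[C@@H](O)[C@H]1C[C@H](OC(=O)CCCCCCCCCCCCC)[C@H](CCCCC)O1 | target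

**Step count**

Total steps: 10. Longest linear sequence: 9 (steps 1–8 and 10); step 9 is a one-step branch.

**Steps most likely to fail**

Step 3 (key step). The syn-1,3-diol may bind titanium as a chelate and disturb the tartrate catalyst, so that discrimination between the two arms is poor or the slow terminal vinyl group does not react; the water-soluble epoxy diol may also be lost on isolation. The fallback sets out from 6 and replaces desymmetrisation by kinetic resolution of a substrate with a single free hydroxyl. Statistical monosilylation (TBSCl 1.0 equiv, imidazole, DMF, 0 °C) should give the racemic ether rac-(3S*,5R*)-5-[(tert-butyldimethylsilyl)oxy]hepta-1,6-dien-3-ol F1. Sharpless kinetic resolution of F1 (Ti(OiPr)4, L-(+)-DIPT, t-BuOOH 0.6 equiv, 4 Å MS, CH2Cl2, −20 °C) should epoxidise only the enantiomer with the free S carbinol, erythro, to (1S,3R)-3-[(tert-butyldimethylsilyl)oxy]-1-[(2R)-oxiran-2-yl]pent-4-en-1-ol F2. The unreacted enantiomer returns meso 6 on desilylation and can be recycled. Buffered desilylation of F2 (TBAF, AcOH, THF, 0 °C) comes back to the route at 7.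

Step 4. C6 is deactivated by the neighbouring C7 hydroxyl and C5 is an unhindered terminus, so ring closure may go 6-endo at C5 or the oxirane may be opened intermolecularly. The fallback sets out from 7 and activates C6 in a different way. Copper-catalysed Grignard opening of the terminal oxirane at C5 (n-BuMgCl 3.5 equiv, CuI 10 mol%, THF, −40 °C) should give (3R,5S,6R)-undec-1-ene-3,5,6-triol F3 with the pentyl chain already in place. Trimethyl orthoacetate with PPTS in CH2Cl2 should convert the C6/C7 diol into the cyclic orthoacetate (2R)-1-[(4S,5R)-2-methoxy-2-methyl-5-pentyl-1,3-dioxolan-4-yl]but-3-en-2-ol F4. Adding BF3·OEt2 to the same pot ionises F4 to the acetoxonium ion, which O9 should open at C6 with inversion (5-membered ring closure) to give (2S,3S,5R)-5-ethenyl-2-pentyloxolan-3-yl acetate F5. Methanolysis (K2CO3, MeOH) comes back to the route at 10, so steps 5 and 6 are bypassed as well.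

Step 10. Chelation between the ring oxygen and the aldehyde may be incomplete, giving poor facial selectivity at C10. The fallback sets out from 14 and sets C10 by reduction instead of addition. Addition of 16 in THF at −78 °C without additive should give the C10 epimer mixture (2S,3S,5R)-5-[(1RS)-1-hydroxydec-9-en-1-yl]-2-pentyloxolan-3-yl tetradecanoate F6. Dess–Martin oxidation should give the ketone (2S,3S,5R)-5-(dec-9-enoyl)-2-pentyloxolan-3-yl tetradecanoate F7. K-Selectride in THF at −78 °C should reduce F7 under Felkin–Anh (polar) control, hydride entering anti to the ring C–O bond, to the threo alcohol, which comes back to the route at 17.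

**Further compounds**

F1 | step 3 | rac-(3S*,5R*)-5-[(tert-butyldimethylsilyl)oxy]hepta-1,6-dien-3-ol (racemate; the enantiomer drawn is the one that is epoxidised) | C=C[C@H](O[Si](C)(C)C(C)(C)C)C[C@H](O)C=C
F2 | step 3 | (1S,3R)-3-[(tert-butyldimethylsilyl)oxy]-1-[(2R)-oxiran-2-yl]pent-4-en-1-ol | C=C[C@H](O[Si](C)(C)C(C)(C)C)C[C@H](O)[C@H]1CO1
F3 | step 4 | (3R,5S,6R)-undec-1-ene-3,5,6-triol | C=C[C@H](O)C[C@H](O)[C@H](O)CCCCC
F4 | step 4 | (2R)-1-[(4S,5R)-2-methoxy-2-methyl-5-pentyl-1,3-dioxolan-4-yl]but-3-en-2-ol (cyclic orthoacetate, orthoester carbon unassigned) | C=C[C@H](O)C[C@@H]1OC(C)(OC)O[C@@H]1CCCCC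
F5 | step 4 | (2S,3S,5R)-5-ethenyl-2-pentyloxolan-3-yl acetate | C=C[C@H]1C[C@H](OC(C)=O)[C@H](CCCCC)O1
F6 | step 10 | (2S,3S,5R)-5-[(1RS)-1-hydroxydec-9-en-1-yl]-2-pentyloxolan-3-yl tetradecanoate (C10 epimer mixture) | C=CCCCCCCCC(O)[C@H]1C[C@H](OC(=O)CCCCCCCCCCCCC)[C@H](CCCCC)O1
F7 | step 10 | (2S,3S,5R)-5-(dec-9-enoyl)-2-pentyloxolan-3-yl tetradecanoate | C=CCCCCCCCC(=O)[C@H]1C[C@H](OC(=O)CCCCCCCCCCCCC)[C@H](CCCCC)O1
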